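**Retrosynthetic overview**
1. Target 18 ⇐ tetramethyl ether 17; the last step is a fourfold O-demethylation.
2. 17 ⇐ pyrrole N–CH2 bond: N-silyl bis(quinolinyl)pyrrole 16 + spiro-azetidinium salt 11, joined by a new fluoride-triggered strain-release C–N coupling.
3. 11 ⇐ (S)-3-methylazecane 8 + 1-bromo-3-chloropropane (two C–N bonds). 8 ⇐ N-nosyl azecane 7 ⇐ ring N–C2 bond by intramolecular Fukuyama–Mitsunobu reaction of 6; the N–C10 bond comes from sulfonamide alkylation of chloro alcohol 4. The stereocentre is bought in with (R)-3-bromo-2-methylpropan-1-ol and extended by a copper-catalysed Grignard coupling.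
4. 16 ⇐ twofold Suzuki coupling of 3,4-dibromo-1-(triisopropylsilyl)pyrrole with the boronate of 5-bromo-6,7-dimethoxyquinoline 13 ⇐ 6,7-dimethoxyquinoline.
5. Ring order: quinoline and pyrrole rings come preformed; the 10-membered azecane ring is closed first (step 3), then the transient azetidinium ring (step 5), which is opened again in step 8.

Assumption: 1, 2, 5, 9, 12 and 14 are bought as catalogue chemicals.

**Route**

Step 1
Reactants: 1 (R)-3-bromo-2-methylpropan-1-ol; 2 1-bromo-6-chlorohexane
Product: 4 (S)-9-chloro-2-methylnonan-1-ol, via 6-chlorohexylmagnesium bromide 3 (not isolated)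
Conditions: 2 (2.4 equiv), Mg, THF, 35 °C; then 1, Li2CuCl4 (3 mol %), THF, −20 → 0 °C; aq. NH4Cl
Reagents that add atoms: none
Why: Kochi-type copper-catalysed Grignard–alkyl bromide cross-coupling (sp3–sp3 C–C bond), in which the first equivalent of 3 only deprotonates the hydroxyl group, the second displaces the primary bromide while the alkyl chloride stays inert, and the stereocentre of 1 is not a reacting atom, so its configuration is carried into 4 unchanged (the descriptor becomes S only through the CIP priorities).

Step 2
Reactants: 4 (S)-9-chloro-2-methylnonan-1-ol; 5 2-nitrobenzenesulfonamide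
Product: 6 N-[(8S)-9-hydroxy-8-methylnonyl]-2-nitrobenzenesulfonamide
Conditions: 5 (3 equiv), K2CO3, NaI (20 mol %), DMF, 70 °C
Reagents that add atoms: none
Why: SN2 N-alkylation of the acidic primary sulfonamide (first alkylation of a Fukuyama amine synthesis) at the unhindered primary chloride with iodide catalysis, where the threefold excess of 5 suppresses dialkylation and the primary alcohol is inert to carbonate.

Step 3
Reactants: 6 N-[(8S)-9-hydroxy-8-methylnonyl]-2-nitrobenzenesulfonamide
Product: 7 (3S)-3-methyl-1-[(2-nitrophenyl)sulfonyl]azecane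
Conditions: PPh3, DIAD, toluene–THF, slow addition of 6 (final 0.01 M), rt
Reagents that add atoms: none
Why: Intramolecular Fukuyama–Mitsunobu reaction in which the activated primary alcohol is displaced by the sulfonamide nitrogen (pKa about 10) to close the ring N–C2 bond, a reaction type known to deliver 8- to 10-membered N-nosyl azacycles, with slow addition holding back oligomers and the adjacent stereocentre not being a reaction site.

Step 4
Reactants: 7 (3S)-3-methyl-1-[(2-nitrophenyl)sulfonyl]azecane
Product: 8 (3S)-3-methylazecane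
Conditions: PhSH, K2CO3, MeCN, 50 °C; acid–base extraction
Reagents that add atoms: none
Why: Fukuyama denosylation, in which thiolate adds ipso to the nitroarene (Meisenheimer complex, SNAr), the sulfonyl group leaves as SO2 and the secondary amine is released without touching the stereocentre.

Step 5
Reactants: 8 (3S)-3-methylazecane; 9 1-bromo-3-chloropropane
Product: 11 (6S)-6-methyl-4-azoniaspiro[3.9]tridecane tetrafluoroborate, via chloropropylamine 10 (not isolated)
Conditions: 9 (2 equiv), K2CO3, MeCN, rt; filter, evaporate excess 9; then AgBF4, MeCN, 50 °C, dark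
Reagents that add atoms: silver tetrafluoroborate, [Ag+].F[B-](F)(F)F
Why: Chemoselective SN2 N-alkylation at the C–Br end of 9 followed by silver-assisted 4-exo-tet intramolecular quaternisation of the 3-chloropropylamine (azetidinium formation), driven to completion by precipitation of AgCl and giving a storable salt with a non-nucleophilic anion.

Step 6
Reactants: 12 6,7-dimethoxyquinoline
Product: 13 5-bromo-6,7-dimethoxyquinoline
Conditions: NBS (1.05 equiv), conc. H2SO4, −20 → 0 °C
Reagents that add atoms: N-bromosuccinimide, O=C1CCC(=O)N1Br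
Why: Electrophilic aromatic bromination of the quinolinium ion, where C5 is ortho to the 6-methoxy group whereas C8 is deactivated by the peri N–H+ and by the push–pull conjugation of the 7-methoxy group to that nitrogen, in line with the 5-selective nitration of 6,7-dimethoxy-4-methylquinoline (recalled from memory, not checked).

Step 7
Reactants: 13 5-bromo-6,7-dimethoxyquinoline; 14 3,4-dibromo-1-(triisopropylsilyl)-1H-pyrrole
Product: 16 5,5'-[1-(triisopropylsilyl)-1H-pyrrole-3,4-diyl]bis(6,7-dimethoxyquinoline), via quinolinyl pinacol boronate 15 (not isolated)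
Conditions: 13 (2.4 equiv), B2pin2 (2.5 equiv), Pd(dppf)Cl2 (4 mol %), KOAc, dioxane, 90 °C; then 14 (1 equiv), Pd(OAc)2/SPhos (5/10 mol %), K3PO4, H2O, 100 °C
Reagents that add atoms: none
Why: Miyaura borylation of the hindered aryl bromide followed in the same flask by a twofold Suzuki–Miyaura coupling at the two C–Br bonds of 14, where the bulky silyl group shields the pyrrole 2- and 5-positions and should survive the phosphate base, and SPhos is chosen for the doubly ortho-flanked aryl–pyrrole bonds.

Step 8
Reactants: 16 5,5'-[1-(triisopropylsilyl)-1H-pyrrole-3,4-diyl]bis(6,7-dimethoxyquinoline); 11 (6S)-6-methyl-4-azoniaspiro[3.9]tridecane tetrafluoroborate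
Product: 17 5,5'-{1-[3-((3S)-3-methylazecan-1-yl)propyl]-1H-pyrrole-3,4-diyl}bis(6,7-dimethoxyquinoline)
Conditions: CsF (3 equiv), 18-crown-6 (10 mol %), DMF, rt, 1 h; then 11 (1.2 equiv), rt → 40 °C
Reagents that add atoms: none
Why: Proposed new method: fluoride-triggered desilylative strain-release N-alkylation, in which fluoride cleaves the N–Si bond to give a caesium pyrrolide without any N–H intermediate or strong base, and this anion, by far the best nucleophile present, opens the spiro-azetidinium ring of 11 by SN2 at one of its two equivalent CH2 groups (about 25 kcal/mol of strain released, so the unstrained azecane CH2–N bonds and the stereocentre stay untouched and the tetrafluoroborate ion cannot compete), forming the N–CH2CH2CH2–N link in one operation; the closest known reaction types are the ring-opening of azetidinium salts by heteroatom nucleophiles and the N-alkylation of azole anions with 3-chloropropylamines.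

Step 9
Reactants: 17 5,5'-{1-[3-((3S)-3-methylazecan-1-yl)propyl]-1H-pyrrole-3,4-diyl}bis(6,7-dimethoxyquinoline)
Product: 18 target
Conditions: BBr3 (14 equiv), CH2Cl2, −78 °C → rt; MeOH, then aq. NaHCO3/Na2S2O4 under Ar
Reagents that add atoms: none
Why: Global O-demethylation of the four aryl methyl ethers with BBr3 (Lewis acid–base adduct, then bromide attack on the methyl group), standard for catechol dimethyl ethers, where the basic nitrogens only consume extra reagent and the air-sensitive catechols are worked up reductively under argon.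

**Compound list**
1 | (R)-3-bromo-2-methylpropan-1-ol | C[C@H](CO)CBr | starting material
2 | 1-bromo-6-chlorohexane | ClCCCCCCBr | starting material
3 | 6-chlorohexylmagnesium bromide | ClCCCCCC[Mg]Br | intermediate
4 | (S)-9-chloro-2-methylnonan-1-ol | C[C@H](CO)CCCCCCCCl | intermediate
5 | 2-nitrobenzenesulfonamide | NS(=O)(=O)c1ccccc1[N+](=O)[O-] | starting material
6 | N-[(8S)-9-hydroxy-8-methylnonyl]-2-nitrobenzenesulfonamide | C[C@H](CO)CCCCCCCNS(=O)(=O)c1ccccc1[N+](=O)[O-] | intermediate
7 | (3S)-3-methyl-1-[(2-nitrophenyl)sulfonyl]azecane | C[C@H]1CCCCCCCN(S(=O)(=O)c2ccccc2[N+](=O)[O-])C1 | intermediate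
8 | (3S)-3-methylazecane | C[C@H]1CCCCCCCNC1 | intermediate
9 | 1-bromo-3-chloropropane | ClCCCBr | starting material
10 | (3S)-1-(3-chloropropyl)-3-methylazecane | C[C@H]1CCCCCCCN(CCCCl)C1 | intermediate
11 | (6S)-6-methyl-4-azoniaspiro[3.9]tridecane tetrafluoroborate | C[C@H]1CCCCCCC[N+]2(CCC2)C1.F[B-](F)(F)F | intermediate
12 | 6,7-dimethoxyquinoline | COc1cc2ncccc2cc1OC | starting material
13 | 5-bromo-6,7-dimethoxyquinoline | COc1cc2ncccc2c(Br)c1OC | intermediate
14 | 3,4-dibromo-1-(triisopropylsilyl)-1H-pyrrole | CC(C)[Si](C(C)C)(C(C)C)n1cc(Br)c(Br)c1 | starting material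
15 | 6,7-dimethoxy-5-(4,4,5,5-tetramethyl-1,3,2-dioxaborolan-2-yl)quinoline | COc1cc2ncccc2c(B2OC(C)(C)C(C)(C)O2)c1OC | intermediate
16 | 5,5'-[1-(triisopropylsilyl)-1H-pyrrole-3,4-diyl]bis(6,7-dimethoxyquinoline) | CC(C)[Si](C(C)C)(C(C)C)n1cc(-c2c(OC)c(OC)cc3ncccc23)c(-c2c(OC)c(OC)cc3ncccc23)c1 | intermediate
17 | 5,5'-{1-[3-((3S)-3-methylazecan-1-yl)propyl]-1H-pyrrole-3,4-diyl}bis(6,7-dimethoxyquinoline) | C[C@H]1CCCCCCCN(CCCn2cc(-c3c(OC)c(OC)cc4ncccc34)c(-c3c(OC)c(OC)cc4ncccc34)c2)C1 | intermediate
18 | 5,5'-{1-[3-((3S)-3-methylazecan-1-yl)propyl]-1H-pyrrole-3,4-diyl}bis(quinoline-6,7-diol) | C[C@H]1CCCCCCCN(CCCn2cc(-c3c(O)c(O)cc4ncccc34)c(-c3c(O)c(O)cc4ncccc34)c2)C1 | target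

**Count and risks**
Total step count: 9. Longest linear sequence: 7 steps (1, 2, 3, 4, 5, 8, 9); steps 6 and 7 form the second branch, which joins at step 8.

The three steps most likely to fail:

(a) Step 3, the ten-membered ring closure. Transannular strain slows the cyclisation, intermolecular alkylation can give the cyclic dimer, and the carbinol is β-branched. The fallback moves the ring-closing bond to the unbranched end (N–C10) and closes it by plain SN2 alkylation. It sets out from 4: an intermolecular Mitsunobu reaction with tert-butyl (2-nitrophenyl)sulfonylcarbamate (PPh3, DIAD, THF) gives tert-butyl [(2S)-9-chloro-2-methylnonyl][(2-nitrophenyl)sulfonyl]carbamate F1. TFA in CH2Cl2 removes the Boc group to give N-[(2S)-9-chloro-2-methylnonyl]-2-nitrobenzenesulfonamide F2. Cs2CO3 and Bu4NI in MeCN at 60 °C (0.01 M) then close the ring, and the route is rejoined at 7.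

(b) Step 7, the one-flask borylation and twofold coupling. The electron-rich boronate 15 is flanked on both sides and may protodeboronate, the second coupling next to the first quinolinyl group may stall, and some silyl group may be lost. The fallback reverses the polarity. It sets out from 14: Miyaura borylation (B2pin2, Pd(dppf)Cl2, KOAc, dioxane, 90 °C) gives 3,4-bis(4,4,5,5-tetramethyl-1,3,2-dioxaborolan-2-yl)-1-(triisopropylsilyl)-1H-pyrrole F3, which is isolated. F3 is coupled twofold with 13 (2.3 equiv; Pd(OAc)2/SPhos, K3PO4, toluene–water, 100 °C), and the route is rejoined at 16.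

(c) Step 8, the proposed new coupling. The pyrrolide or fluoride may act as a base and open 11 by Hofmann-type elimination, fluoride may open the azetidinium ring itself, and the pyrrolide may alkylate at C2. The fallback uses known chemistry. It sets out from 16: Bu4NF in THF gives 5,5'-(1H-pyrrole-3,4-diyl)bis(6,7-dimethoxyquinoline) F4. NaH in DMF with excess 9 gives 5,5'-[1-(3-chloropropyl)-1H-pyrrole-3,4-diyl]bis(6,7-dimethoxyquinoline) F5, the bromide being displaced selectively. Heating F5 with amine 8, K2CO3 and NaI in MeCN at 80 °C forms the amine C–N bond, and the route is rejoined at 17; step 5 is then not needed.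

Further compounds
F1 | step 3 | tert-butyl [(2S)-9-chloro-2-methylnonyl][(2-nitrophenyl)sulfonyl]carbamate | C[C@H](CN(C(=O)OC(C)(C)C)S(=O)(=O)c1ccccc1[N+](=O)[O-])CCCCCCCCl
F2 | step 3 | N-[(2S)-9-chloro-2-methylnonyl]-2-nitrobenzenesulfonamide | C[C@H](CNS(=O)(=O)c1ccccc1[N+](=O)[O-])CCCCCCCCl
F3 | step 7 | 3,4-bis(4,4,5,5-tetramethyl-1,3,2-dioxaborolan-2-yl)-1-(triisopropylsilyl)-1H-pyrrole | CC(C)[Si](C(C)C)(C(C)C)n1cc(B2OC(C)(C)C(C)(C)O2)c(B2OC(C)(C)C(C)(C)O2)c1
F4 | step 8 | 5,5'-(1H-pyrrole-3,4-diyl)bis(6,7-dimethoxyquinoline) | c1[nH]cc(-c2c(OC)c(OC)cc3ncccc23)c1-c1c(OC)c(OC)cc2ncccc12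
F5 | step 8 | 5,5'-[1-(3-chloropropyl)-1H-pyrrole-3,4-diyl]bis(6,7-dimethoxyquinoline) | ClCCCn1cc(-c2c(OC)c(OC)cc3ncccc23)c(-c2c(OC)c(OC)cc3ncccc23)c1
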